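## Retrosynthetic overview

1. The target comes from O-sulfation of the free (E)-5-alkylidene-3-methyltetronic acid. Its butenolide ring, the only ring built, is closed by a Dieckmann reaction of an acyclic (E)-α-propanoyloxy acrylate, so the exocyclic geometry is fixed by a kinetic olefination before the ring exists.
2. The acrylate comes from an α-methyl aldehyde, which comes from a primary bromide. The chain is assembled by two hydroboration/B-alkyl Suzuki couplings: a chiral C5 bromoalkene with (E)-1-iodo-2-methylpenta-1,4-diene, then with 4-bromo-2-(furan-3-ylmethyl)furan.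
3. Key step: the C5 bromoalkene, which carries the only stereocentre, is made by an enantioselective copper-catalysed SN2' methylation that breaks the symmetry of (E)-1,4-dibromobut-2-ene. The surviving C–Br later becomes the aldehyde carbon.
4. The bis-furan bromide comes from furfural (C4 bromination) and 3-bromofuran (addition, then deoxygenation).
5. Ring order: both furans are bought as aromatics and carried through; the butenolide is closed in the penultimate step; the sulfate goes on last.

Assumption: the target is made exactly as drawn, i.e. E at the exocyclic enol-lactone double bond (side chain cis to C4–O), S at the methyl-bearing carbon and E in the chain; in step 5 the Taniaphos enantiomer is the one that gives the S bromide.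

## Route

Step 1
Reactants: 1 furan-2-carbaldehyde (furfural)
Product: 2 4-bromofuran-2-carbaldehyde
Conditions: AlCl3 (2.3 equiv), Br2 (1.05 equiv), CH2Cl2, 0 °C → rt; chromatography to remove 4,5-dibromo aldehyde
Reagents that add atoms: bromine, BrBr
Why: Swamping-catalyst electrophilic bromination, in which the AlCl3-complexed formyl group deactivates C3 and C5 so that bromine enters C4.

Step 2
Reactants: 3 3-bromofuran; 2 4-bromofuran-2-carbaldehyde
Product: 5 (4-bromofuran-2-yl)(furan-3-yl)methanol, via furan-3-yllithium 4 (not isolated)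
Conditions: 3, n-BuLi (1.0 equiv), THF, −78 °C; then 2, −78 °C; aq. NH4Cl
Reagents that add atoms: none
Why: Bromine–lithium exchange gives furan-3-yllithium (stable at −78 °C), which adds 1,2 to the aldehyde faster than it exchanges with the ring bromide; the racemic carbinol centre is removed in step 3.

Step 3
Reactants: 5 (4-bromofuran-2-yl)(furan-3-yl)methanol
Product: 6 4-bromo-2-(furan-3-ylmethyl)furan
Conditions: Et3SiH (3 equiv), CF3CO2H (4 equiv), CH2Cl2, −20 → 0 °C
Reagents that add atoms: none
Why: Ionic hydrogenation, in which the doubly furyl-stabilised carbocation is trapped by silane hydride faster than it alkylates another furan at low temperature.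

Step 4
Reactants: 7 pent-1-en-4-yne
Product: 9 (1E)-1-iodo-2-methylpenta-1,4-diene, via alkenyldimethylalane 8 (not isolated)
Conditions: Me3Al (2 equiv), Cp2ZrCl2 (0.2 equiv), CH2Cl2, 0 °C → rt; then I2, THF, −30 → 0 °C
Reagents that add atoms: trimethylaluminium, C[Al](C)C; iodine, II
Why: Negishi zirconium-catalysed carboalumination adds Me–Al syn across the terminal alkyne (Al on the terminal carbon) and iodinolysis with retention gives the E iodide, the isolated alkene being inert under these conditions.

Step 5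
Reactants: 10 (2E)-1,4-dibromobut-2-ene
Product: 11 (3S)-4-bromo-3-methylbut-1-ene
Conditions: MeMgBr (1.15 equiv, slow addition), CuBr·SMe2 (1 mol%), Taniaphos (1.2 mol%), CH2Cl2, −75 °C; distilled and used as a solution
Reagents that add atoms: methylmagnesium bromide, C[Mg]Br
Why: Copper-catalysed asymmetric allylic alkylation of a symmetric bis-allylic dibromide, in which the chiral copper–diphosphine complex delivers methyl anti-SN2' to one enantiotopic alkene face (the two alkene carbons are equivalent, so only facial and SN2'/SN2 selectivity matter) and sets the S centre, while the second C–Br is left as a non-allylic primary bromide.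

Step 6
Reactants: 11 (3S)-4-bromo-3-methylbut-1-ene; 9 (1E)-1-iodo-2-methylpenta-1,4-diene
Product: 13 (4E,8S)-9-bromo-4,8-dimethylnona-1,4-diene, via B-alkyl-9-BBN borane 12 (not isolated)
Conditions: 9-BBN (1.0 equiv, limiting relative to 11), THF, 0 °C → rt; then 9, Pd(dppf)Cl2 (5 mol%), AsPh3, Cs2CO3, DMF/H2O, rt
Reagents that add atoms: none
Why: Anti-Markovnikov hydroboration of the vinyl group followed by B-alkyl Suzuki–Miyaura coupling with retention of the E iodide geometry; the stereocentre is not touched and the unactivated primary bromide does not react with the palladium–dppf catalyst at room temperature.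

Step 7
Reactants: 13 (4E,8S)-9-bromo-4,8-dimethylnona-1,4-diene; 6 4-bromo-2-(furan-3-ylmethyl)furan
Product: 15 4-[(4E,8S)-9-bromo-4,8-dimethylnon-4-en-1-yl]-2-(furan-3-ylmethyl)furan, via B-alkyl-9-BBN borane 14 (not isolated)
Conditions: 9-BBN (1.05 equiv), THF, 0 °C → rt; then 6, Pd(OAc)2 (3 mol%), SPhos, K3PO4, THF/H2O, 40 °C
Reagents that add atoms: none
Why: 9-BBN selects the monosubstituted over the trisubstituted alkene and the primary alkylborane undergoes B-alkyl Suzuki–Miyaura coupling with the heteroaryl bromide, which adds to palladium far faster than the alkyl bromide.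

Step 8
Reactants: 15 4-[(4E,8S)-9-bromo-4,8-dimethylnon-4-en-1-yl]-2-(furan-3-ylmethyl)furan
Product: 16 (2S,5E)-9-[5-(furan-3-ylmethyl)furan-3-yl]-2,6-dimethylnon-5-enal
Conditions: Me3NO (anhydrous, 4 equiv), NaI (0.2 equiv), DMSO, 25–35 °C; used at once
Reagents that add atoms: trimethylamine N-oxide, C[N+](C)(C)[O-]
Why: Kornblum-type (Ganem) oxidation, in which the N-oxide oxygen displaces the halide by SN2 and loss of trimethylammonium gives the aldehyde under mild non-acidic conditions that limit epimerisation of the α-stereocentre.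

Step 9
Reactants: 17 bis(2,2,2-trifluoroethyl) phosphonate; 18 methyl 2-oxoacetate (methyl glyoxylate)
Product: 20 methyl 2-[bis(2,2,2-trifluoroethoxy)phosphoryl]-2-(propanoyloxy)acetate, via hydroxyphosphonate 19 (not isolated)
Conditions: toluene, 60 °C (no base); then EtCOCl, pyridine, CH2Cl2, −20 → 0 °C
Reagents that add atoms: propanoyl chloride, CCC(=O)Cl
Why: Pudovik addition of the H-phosphonate to the glyoxylate carbonyl followed by O-acylation, with base-free addition and cold pyridine acylation chosen to avoid phospha-Brook rearrangement.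

Step 10
Reactants: 16 (2S,5E)-9-[5-(furan-3-ylmethyl)furan-3-yl]-2,6-dimethylnon-5-enal; 20 methyl 2-[bis(2,2,2-trifluoroethoxy)phosphoryl]-2-(propanoyloxy)acetate
Product: 21 methyl (2E,4S,7E)-11-[5-(furan-3-ylmethyl)furan-3-yl]-4,8-dimethyl-2-(propanoyloxy)undeca-2,7-dienoate
Conditions: 20 (1.3 equiv), KN(SiMe3)2, 18-crown-6, THF, −78 °C; then 16, −78 °C
Reagents that add atoms: none
Why: Proposed new method: a Still–Gennari-type Horner–Wadsworth–Emmons olefination with an α-acyloxy phosphonoacetate, in which the trifluoroethyl phosphonate and the crown-complexed potassium make addition irreversible and elimination fast, so the kinetic adduct gives the alkene with the aldehyde substituent cis to CO2Me (the 2E enol ester, which becomes the E exocyclic bond), as is known for the α-methyl, α-bromo and α-fluoro bis(trifluoroethyl) phosphonoacetates; the S centre is not touched at −78 °C.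

Step 11
Reactants: 21 methyl (2E,4S,7E)-11-[5-(furan-3-ylmethyl)furan-3-yl]-4,8-dimethyl-2-(propanoyloxy)undeca-2,7-dienoate
Product: 22 (5E)-5-[(2S,5E)-9-[5-(furan-3-ylmethyl)furan-3-yl]-2,6-dimethylnon-5-en-1-ylidene]-4-hydroxy-3-methylfuran-2(5H)-one
Conditions: LiN(SiMe3)2 (2.3 equiv), THF, −78 → −20 °C; aq. HCl to pH 3 at 0 °C; kept cold and dark
Reagents that add atoms: none
Why: Dieckmann (intramolecular Claisen) condensation of an enol ester, in which the propanoate enolate attacks the conjugated methyl ester (5-exo-trig) and expels methoxide to give the tetronate anion; the C=C bond takes no part, so the E geometry and the S centre are carried through, as in the known closure of enol esters to pulvinones.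

Step 12
Reactants: 22 (5E)-5-[(2S,5E)-9-[5-(furan-3-ylmethyl)furan-3-yl]-2,6-dimethylnon-5-en-1-ylidene]-4-hydroxy-3-methylfuran-2(5H)-one
Product: 23 (5E)-5-[(2S,5E)-9-[5-(furan-3-ylmethyl)furan-3-yl]-2,6-dimethylnon-5-en-1-ylidene]-3-methyl-4-(sulfooxy)furan-2(5H)-one (target)
Conditions: SO3·pyridine (3 equiv), pyridine, 0 °C → rt; then H+-form sulfonic acid resin, MeOH, 0 °C (stored as the sodium salt after NaHCO3)
Reagents that add atoms: sulfur trioxide–pyridine complex, [O-]S(=O)(=O)[n+]1ccccc1
Why: O-sulfation of the acidic tetronic enol with a sulfur trioxide–amine complex, which is much faster at 0 °C than C-sulfonation of the furans and does not touch the alkenes or the stereocentre.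

## Compound list

1 | furan-2-carbaldehyde (furfural) | O=Cc1ccco1 | starting material
2 | 4-bromofuran-2-carbaldehyde | O=Cc1cc(Br)co1 | intermediate
3 | 3-bromofuran | Brc1ccoc1 | starting material
4 | furan-3-yllithium | [Li]c1ccoc1 | intermediate
5 | (4-bromofuran-2-yl)(furan-3-yl)methanol (racemic) | OC(c1cc(Br)co1)c1ccoc1 | intermediate
6 | 4-bromo-2-(furan-3-ylmethyl)furan | Brc1coc(Cc2ccoc2)c1 | intermediate
7 | pent-1-en-4-yne | C=CCC#C | starting material
8 | dimethyl[(1E)-2-methylpenta-1,4-dien-1-yl]alane | C[Al](C)/C=C(\C)CC=C | intermediate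
9 | (1E)-1-iodo-2-methylpenta-1,4-diene | I/C=C(\C)CC=C | intermediate
10 | (2E)-1,4-dibromobut-2-ene | BrC/C=C/CBr | starting material
11 | (3S)-4-bromo-3-methylbut-1-ene | BrC[C@@H](C)C=C | intermediate
12 | 9-[(3S)-4-bromo-3-methylbutyl]-9-borabicyclo[3.3.1]nonane | BrC[C@@H](C)CCB1C2CCCC1CCC2 | intermediate
13 | (4E,8S)-9-bromo-4,8-dimethylnona-1,4-diene | BrC[C@@H](C)CC/C=C(\C)CC=C | intermediate
14 | 9-[(4E,8S)-9-bromo-4,8-dimethylnon-4-en-1-yl]-9-borabicyclo[3.3.1]nonane | BrC[C@@H](C)CC/C=C(\C)CCCB1C2CCCC1CCC2 | intermediate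
15 | 4-[(4E,8S)-9-bromo-4,8-dimethylnon-4-en-1-yl]-2-(furan-3-ylmethyl)furan | BrC[C@@H](C)CC/C=C(\C)CCCc1coc(Cc2ccoc2)c1 | intermediate
16 | (2S,5E)-9-[5-(furan-3-ylmethyl)furan-3-yl]-2,6-dimethylnon-5-enal | O=C[C@@H](C)CC/C=C(\C)CCCc1coc(Cc2ccoc2)c1 | intermediate
17 | bis(2,2,2-trifluoroethyl) phosphonate | [H]P(=O)(OCC(F)(F)F)OCC(F)(F)F | starting material
18 | methyl 2-oxoacetate (methyl glyoxylate) | COC(=O)C=O | starting material
19 | methyl 2-[bis(2,2,2-trifluoroethoxy)phosphoryl]-2-hydroxyacetate | COC(=O)C(O)P(=O)(OCC(F)(F)F)OCC(F)(F)F | intermediate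
20 | methyl 2-[bis(2,2,2-trifluoroethoxy)phosphoryl]-2-(propanoyloxy)acetate | CCC(=O)OC(C(=O)OC)P(=O)(OCC(F)(F)F)OCC(F)(F)F | intermediate
21 | methyl (2E,4S,7E)-11-[5-(furan-3-ylmethyl)furan-3-yl]-4,8-dimethyl-2-(propanoyloxy)undeca-2,7-dienoate | CCC(=O)O/C(C(=O)OC)=C/[C@@H](C)CC/C=C(\C)CCCc1coc(Cc2ccoc2)c1 | intermediate
22 | (5E)-5-[(2S,5E)-9-[5-(furan-3-ylmethyl)furan-3-yl]-2,6-dimethylnon-5-en-1-ylidene]-4-hydroxy-3-methylfuran-2(5H)-one | CC1=C(O)/C(=C\[C@@H](C)CC/C=C(\C)CCCc2coc(Cc3ccoc3)c2)OC1=O | intermediate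
23 | (5E)-5-[(2S,5E)-9-[5-(furan-3-ylmethyl)furan-3-yl]-2,6-dimethylnon-5-en-1-ylidene]-3-methyl-4-(sulfooxy)furan-2(5H)-one | CC1=C(OS(=O)(=O)O)/C(=C\[C@@H](C)CC/C=C(\C)CCCc2coc(Cc3ccoc3)c2)OC1=O | target

## Step count and risks

Total: 12 steps. Longest linear sequence: 8 steps (1, 2, 3, 7, 8, 10, 11, 12).

The three steps most likely to fail are steps 10, 5 and 8, in that order of risk; the fallbacks are given in route order.

**Step 5.** The SN2' methylation of the dibromide may give insufficient ee or regioselectivity with MeMgBr. In addition, 11 is volatile, and its borane 12 carries a bromide that could cyclise onto boron under base. The fallback sets out from 10 and comes back at 13; it gives up the symmetric electrophile and carries an oxygen handle instead.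
- Statistical mono-substitution of 10 (3 equiv) with PhCO2Na in DMF gives (2E)-4-bromobut-2-en-1-yl benzoate F1, a non-volatile, UV-active allylic bromide.
- The same copper/Taniaphos SN2' methylation with MeMgBr, on a substrate class where it is best established and the ee can be read by HPLC, gives (2S)-2-methylbut-3-en-1-yl benzoate F2.
- 9-BBN converts F2 into 9-[(3S)-4-(benzoyloxy)-3-methylbutyl]-9-borabicyclo[3.3.1]nonane F3, which is coupled with 9 under the step 6 conditions to give (2S,5E)-2,6-dimethylnona-5,8-dien-1-yl benzoate F4.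
- K2CO3 in MeOH gives (2S,5E)-2,6-dimethylnona-5,8-dien-1-ol F5, and CBr4/PPh3 in CH2Cl2 turns F5 into 13.

**Step 8.** The β-branched primary bromide may be displaced slowly by the N-oxide, and the trimethylamine formed could erode the new α-stereocentre. The fallback sets out from 15 and comes back at 16; it replaces the oxidative displacement by substitution, hydrolysis and a separate neutral oxidation.
- CsOAc and 18-crown-6 in DMF at 70 °C give (2S,5E)-9-[5-(furan-3-ylmethyl)furan-3-yl]-2,6-dimethylnon-5-en-1-yl acetate F6.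
- K2CO3 in MeOH gives (2S,5E)-9-[5-(furan-3-ylmethyl)furan-3-yl]-2,6-dimethylnon-5-en-1-ol F7.
- Dess–Martin periodinane buffered with NaHCO3 gives 16.

**Step 10.** The cis-to-ester (2E) selectivity of the α-acyloxy reagent is extrapolated, and a Z-rich enol ester would lead to the wrong alkylidene isomer. The fallback sets out from 16 and comes back at 22, replacing steps 10 and 11 by a vinylogous aldol and a stereospecific syn-dehydration.
- Commercial 4-hydroxy-3-methylfuran-2(5H)-one and allyl alcohol under Mitsunobu conditions (PPh3, diisopropyl azodicarboxylate) give 3-methyl-4-(prop-2-en-1-yloxy)furan-2(5H)-one F8.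
- TBSOTf and Et3N give the aromatic silyloxyfuran tert-butyl(dimethyl){[3-methyl-4-(prop-2-en-1-yloxy)furan-2-yl]oxy}silane F9.
- A BF3·OEt2-promoted vinylogous Mukaiyama aldol of F9 with 16 at −78 °C is expected to favour the threo adduct (ring O and OH threo): (5S)-5-[(1R,2S,5E)-9-[5-(furan-3-ylmethyl)furan-3-yl]-1-hydroxy-2,6-dimethylnon-5-en-1-yl]-3-methyl-4-(prop-2-en-1-yloxy)furan-2(5H)-one F10. Its (5R,1S) threo partner reacts alike.
- Burgess reagent (syn-elimination, which from the threo adduct places the chain cis to C4) gives (5E)-5-[(2S,5E)-9-[5-(furan-3-ylmethyl)furan-3-yl]-2,6-dimethylnon-5-en-1-ylidene]-3-methyl-4-(prop-2-en-1-yloxy)furan-2(5H)-one F11.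
- Pd(PPh3)4 and morpholine remove the allyl group under neutral conditions to give 22.

## Further compounds

F1 | step 5 | (2E)-4-bromobut-2-en-1-yl benzoate | O=C(OC/C=C/CBr)c1ccccc1
F2 | step 5 | (2S)-2-methylbut-3-en-1-yl benzoate | O=C(OC[C@@H](C)C=C)c1ccccc1
F3 | step 5 | 9-[(3S)-4-(benzoyloxy)-3-methylbutyl]-9-borabicyclo[3.3.1]nonane | O=C(OC[C@@H](C)CCB1C2CCCC1CCC2)c1ccccc1
F4 | step 5 | (2S,5E)-2,6-dimethylnona-5,8-dien-1-yl benzoate | O=C(OC[C@@H](C)CC/C=C(\C)CC=C)c1ccccc1
F5 | step 5 | (2S,5E)-2,6-dimethylnona-5,8-dien-1-ol | OC[C@@H](C)CC/C=C(\C)CC=C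
F6 | step 8 | (2S,5E)-9-[5-(furan-3-ylmethyl)furan-3-yl]-2,6-dimethylnon-5-en-1-yl acetate | CC(=O)OC[C@@H](C)CC/C=C(\C)CCCc1coc(Cc2ccoc2)c1
F7 | step 8 | (2S,5E)-9-[5-(furan-3-ylmethyl)furan-3-yl]-2,6-dimethylnon-5-en-1-ol | OC[C@@H](C)CC/C=C(\C)CCCc1coc(Cc2ccoc2)c1
F8 | step 10 | 3-methyl-4-(prop-2-en-1-yloxy)furan-2(5H)-one | CC1=C(OCC=C)COC1=O
F9 | step 10 | tert-butyl(dimethyl){[3-methyl-4-(prop-2-en-1-yloxy)furan-2-yl]oxy}silane | Cc1c(OCC=C)coc1O[Si](C)(C)C(C)(C)C
F10 | step 10 | (5S)-5-[(1R,2S,5E)-9-[5-(furan-3-ylmethyl)furan-3-yl]-1-hydroxy-2,6-dimethylnon-5-en-1-yl]-3-methyl-4-(prop-2-en-1-yloxy)furan-2(5H)-one | CC1=C(OCC=C)[C@H]([C@H](O)[C@@H](C)CC/C=C(\C)CCCc2coc(Cc3ccoc3)c2)OC1=O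
F11 | step 10 | (5E)-5-[(2S,5E)-9-[5-(furan-3-ylmethyl)furan-3-yl]-2,6-dimethylnon-5-en-1-ylidene]-3-methyl-4-(prop-2-en-1-yloxy)furan-2(5H)-one | CC1=C(OCC=C)/C(=C\[C@@H](C)CC/C=C(\C)CCCc2coc(Cc3ccoc3)c2)OC1=O
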